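**Retrosynthetic overview**
- The target is reached from a benzyl-ester, dioxolane-protected depside by ketal hydrolysis and then hydrogenolysis.
- The strategy rests on ring A being a 2,4-dihydroxy-6-alkylbenzoate: its six ring carbons and the depside carbonyl map onto C2–C7 and C1 of a 3,5,7-trioxooctanoate. The hydroxyls sit on the carbons from C3 and C5, and the masked 2-oxononyl chain on the carbon from C7. Ring A is therefore cut at its C1–C6 bond (chain C2–C7) by an aldol/aromatization of the open-chain trioxo aryl ester; it is the only ring formed.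
- The trioxo aryl ester comes from capture of an acylketene (thermolysis of a diketo-dioxinone) by the ring B phenol, so the hindered depside C–O bond exists before ring A does.
- The diketo-dioxinone comes from 2,2,6-trimethyl-4H-1,3-dioxin-4-one by two acylations: acetyl chloride, then the Weinreb amide of ketal-protected 3-oxodecanoic acid.
- The ring B phenol comes from 5-heptylresorcinol by carboxylation, benzyl ester formation, and differentiation of the two phenols (allyl at O-4, methyl at O-6, deallylation).

Key step: step 11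

Remark: the target has no stereocentre; all β-dicarbonyl compounds are drawn as keto tautomers although they will exist as keto–enol mixtures.

**Step 1**
Reactants: 1 methyl 3-oxodecanoate
Product: 2 methyl 2-(2-heptyl-1,3-dioxolan-2-yl)acetate
Conditions: ethylene glycol, p-TsOH·H2O (cat.), PhMe, reflux, Dean–Stark
Reagents that add atoms: ethylene glycol, OCCO
Why: Acid-catalysed ketalization of the ketone of a β-keto ester with azeotropic removal of water is a standard dioxolane protection, and the ester carbonyl does not ketalize.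

**Step 2**
Reactants: 2 methyl 2-(2-heptyl-1,3-dioxolan-2-yl)acetate
Product: 3 2-(2-heptyl-1,3-dioxolan-2-yl)-N-methoxy-N-methylacetamide
Conditions: MeNH(OMe)·HCl, i-PrMgCl, THF, −20 to 0 °C
Reagents that add atoms: N,O-dimethylhydroxylamine hydrochloride, CNOC.Cl
Why: The chloromagnesium amide of N,O-dimethylhydroxylamine, formed in the flask, converts the methyl ester directly into the Weinreb amide (ester aminolysis) at low temperature, where the dioxolane is left alone.

**Step 3**
Reactants: 4 2,2,6-trimethyl-4H-1,3-dioxin-4-one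
Product: 6 2,2-dimethyl-6-(2-oxopropyl)-4H-1,3-dioxin-4-one, via lithium dienolate 5 (not isolated)
Conditions: LiN(SiMe3)2, THF, −78 °C; then AcCl (0.5 equiv relative to enolate), −78 °C
Reagents that add atoms: acetyl chloride, CC(=O)Cl
Why: Deprotonation of the 6-methyl group gives the vinylogous dienolate 5, which is C-acylated at the γ-carbon by acetyl chloride (vinylogous Claisen condensation); the enolate is used in excess because the product is more acidic than 4.

**Step 4**
Reactants: 6 2,2-dimethyl-6-(2-oxopropyl)-4H-1,3-dioxin-4-one; 3 2-(2-heptyl-1,3-dioxolan-2-yl)-N-methoxy-N-methylacetamide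
Product: 8 6-[5-(2-heptyl-1,3-dioxolan-2-yl)-2,4-dioxopentyl]-2,2-dimethyl-4H-1,3-dioxin-4-one, via dilithium dianion 7 (not isolated)
Conditions: LiN(i-Pr)2 (2.1 equiv), THF, −78 °C; then 3, −78 to −20 °C; aq. NH4Cl
Reagents that add atoms: none
Why: Double deprotonation gives dianion 7, whose more reactive terminal carbanion adds to the Weinreb amide (Claisen-type acylation), and the chelated tetrahedral intermediate prevents over-addition and releases the 1,3-diketone only on quench.

**Step 5**
Reactants: 9 5-heptylresorcinol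
Product: 10 2-heptyl-4,6-dihydroxybenzoic acid
Conditions: MeOMgOCO2Me (2 M in DMF), 120 °C; then cold aq. HCl
Reagents that add atoms: methyl magnesium carbonate, CO[Mg]OC(=O)OC
Why: Methyl magnesium carbonate carboxylates the resorcinol ortho to a hydroxyl through a magnesium chelate (Kolbe–Schmitt-type carboxylation), which with 5-alkylresorcinols should give the 2,4-dihydroxy-6-alkylbenzoic acid.

**Step 6**
Reactants: 10 2-heptyl-4,6-dihydroxybenzoic acid
Product: 11 benzyl 2-heptyl-4,6-dihydroxybenzoate
Conditions: BnBr, KHCO3, DMF, 20 °C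
Reagents that add atoms: benzyl bromide, BrCc1ccccc1
Why: Under hydrogen carbonate only the carboxylate is formed, so SN2 alkylation with benzyl bromide should give the ester alone, and room temperature avoids decarboxylation of the acid.

**Step 7**
Reactants: 11 benzyl 2-heptyl-4,6-dihydroxybenzoate
Product: 12 benzyl 2-heptyl-6-hydroxy-4-(prop-2-en-1-yloxy)benzoate
Conditions: allyl bromide (1.05 equiv), K2CO3, acetone, 20 to 40 °C
Reagents that add atoms: allyl bromide, C=CCBr
Why: The 4-hydroxyl is the more acidic, unchelated phenol, whereas the 6-hydroxyl is hydrogen-bonded to the ester carbonyl, so Williamson etherification with one equivalent of allyl bromide should be selective for O-4.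

**Step 8**
Reactants: 12 benzyl 2-heptyl-6-hydroxy-4-(prop-2-en-1-yloxy)benzoate
Product: 13 benzyl 2-heptyl-6-methoxy-4-(prop-2-en-1-yloxy)benzoate
Conditions: MeI, K2CO3, DMF, 40 °C
Reagents that add atoms: iodomethane, CI
Why: With O-4 blocked, the chelated 6-hydroxyl is methylated under more forcing Williamson conditions in DMF, and the benzyl ester is stable to anhydrous carbonate.

**Step 9**
Reactants: 13 benzyl 2-heptyl-6-methoxy-4-(prop-2-en-1-yloxy)benzoate
Product: 14 benzyl 2-heptyl-4-hydroxy-6-methoxybenzoate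
Conditions: Pd(PPh3)4 (cat.), morpholine, THF, 20 °C
Reagents that add atoms: none
Why: Zerovalent palladium ionizes the aryl allyl ether to a π-allyl complex that morpholine captures (Tsuji–Trost deallylation), leaving the benzyl ester and the methyl ether untouched.

**Step 10**
Reactants: 8 6-[5-(2-heptyl-1,3-dioxolan-2-yl)-2,4-dioxopentyl]-2,2-dimethyl-4H-1,3-dioxin-4-one; 14 benzyl 2-heptyl-4-hydroxy-6-methoxybenzoate
Product: 16 benzyl 2-heptyl-4-{[8-(2-heptyl-1,3-dioxolan-2-yl)-3,5,7-trioxooctanoyl]oxy}-6-methoxybenzoate, via acylketene 15 (not isolated)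
Conditions: PhMe, 110 °C, 14 in 1.5-fold excess; solvent removed and crude 16 used directly
Reagents that add atoms: none
Why: Thermal retro-hetero-Diels–Alder fragmentation of the dioxinone releases acetone and acylketene 15, which the unhindered 4-hydroxyl of 14 (flanked by two ring hydrogens) should capture to give the β-keto aryl ester, a known mode of acylketene trapping by phenols.

**Step 11**
Reactants: 16 benzyl 2-heptyl-4-{[8-(2-heptyl-1,3-dioxolan-2-yl)-3,5,7-trioxooctanoyl]oxy}-6-methoxybenzoate
Product: 18 benzyl 4-({2,4-dihydroxy-6-[(2-heptyl-1,3-dioxolan-2-yl)methyl]benzoyl}oxy)-2-heptyl-6-methoxybenzoate, via cyclic aldol adduct 17 (not isolated)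
Conditions: Et3N (3 equiv), CH2Cl2, 0 to 20 °C
Reagents that add atoms: none
Why: Triethylamine deprotonates the doubly activated C2 methylene between the aryl ester and the C3 ketone, and the enolate adds to the C7 ketone to give cyclic aldol adduct 17, which loses water by E1cB and tautomerizes at C3 and C5 to the aromatic 2,4-dihydroxybenzoate. The closest known reaction type is the base-mediated aldol cyclization and dehydrative aromatization of 3,5,7-triketo esters obtained by acylketene capture, which gives 6-substituted resorcylates. Ring A is closed in a 6-(enolexo)-exo-trig mode by forming the chain C2–C7 bond, which becomes the C1–C6 bond of the arene. No stereocentre remains in 18, because the two transient centres of 17 are erased on aromatization. The step needs the aldol to win over Claisen closure of C6 onto the ester carbonyl and over lactonization to a 4-hydroxy-2-pyrone, both of which would expel the phenoxide of 14; for triketo esters the aldol is the preferred cyclization under weak base, whereas Claisen closure needs chelating metal alkoxides and pyrone formation needs acid or heat, so an amine base in an aprotic solvent at 0 °C should favour it. The dioxolane at C9 removes the competing aldol of C4 onto C9 and leaves C8 only singly activated, so no other carbocycle can form.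

**Step 12**
Reactants: 18 benzyl 4-({2,4-dihydroxy-6-[(2-heptyl-1,3-dioxolan-2-yl)methyl]benzoyl}oxy)-2-heptyl-6-methoxybenzoate
Product: 19 benzyl 4-{[2,4-dihydroxy-6-(2-oxononyl)benzoyl]oxy}-2-heptyl-6-methoxybenzoate
Conditions: 1 M aq. HCl/THF (1:4), 20 °C, short reaction time
Reagents that add atoms: water, O
Why: Acid-catalysed hydrolysis of a dialkyl ketone dioxolane is fast at room temperature, the aryl and benzyl esters are stable to dilute aqueous acid, and brief exposure at 20 °C should avoid enol-lactonization of the freed ketone onto the depside carbonyl.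

**Step 13**
Reactants: 19 benzyl 4-{[2,4-dihydroxy-6-(2-oxononyl)benzoyl]oxy}-2-heptyl-6-methoxybenzoate
Product: 20 4-{[2,4-dihydroxy-6-(2-oxononyl)benzoyl]oxy}-2-heptyl-6-methoxybenzoic acid
Conditions: H2 (1 atm), 10% Pd/C, EtOAc, 20 °C
Reagents that add atoms: none
Why: Hydrogenolysis of the benzyl ester over Pd/C is neutral, so the depside ester, the dialkyl ketone and the free phenols should not be touched.

**Compound list**
1 | methyl 3-oxodecanoate | CCCCCCCC(=O)CC(=O)OC | starting material
2 | methyl 2-(2-heptyl-1,3-dioxolan-2-yl)acetate | CCCCCCCC1(CC(=O)OC)OCCO1 | intermediate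
3 | 2-(2-heptyl-1,3-dioxolan-2-yl)-N-methoxy-N-methylacetamide | CCCCCCCC1(CC(=O)N(C)OC)OCCO1 | intermediate
4 | 2,2,6-trimethyl-4H-1,3-dioxin-4-one | CC1=CC(=O)OC(C)(C)O1 | starting material
5 | lithium 2,2-dimethyl-6-methylidene-6H-1,3-dioxin-4-olate (lithium dienolate of 4) | [Li+].[O-]C1=CC(=C)OC(C)(C)O1 | intermediate (not isolated)
6 | 2,2-dimethyl-6-(2-oxopropyl)-4H-1,3-dioxin-4-one | CC(=O)CC1=CC(=O)OC(C)(C)O1 | intermediate
7 | dilithium dianion of 6 (terminal enolate CH2=C(O−) conjugated to the ring dienolate) | [Li+].[Li+].C=C([O-])C=C1C=C([O-])OC(C)(C)O1 | intermediate (not isolated)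
8 | 6-[5-(2-heptyl-1,3-dioxolan-2-yl)-2,4-dioxopentyl]-2,2-dimethyl-4H-1,3-dioxin-4-one | CCCCCCCC1(CC(=O)CC(=O)CC2=CC(=O)OC(C)(C)O2)OCCO1 | intermediate
9 | 5-heptylresorcinol | CCCCCCCc1cc(O)cc(O)c1 | starting material
10 | 2-heptyl-4,6-dihydroxybenzoic acid | CCCCCCCc1cc(O)cc(O)c1C(=O)O | intermediate
11 | benzyl 2-heptyl-4,6-dihydroxybenzoate | CCCCCCCc1cc(O)cc(O)c1C(=O)OCc1ccccc1 | intermediate
12 | benzyl 2-heptyl-6-hydroxy-4-(prop-2-en-1-yloxy)benzoate | CCCCCCCc1cc(OCC=C)cc(O)c1C(=O)OCc1ccccc1 | intermediate
13 | benzyl 2-heptyl-6-methoxy-4-(prop-2-en-1-yloxy)benzoate | CCCCCCCc1cc(OCC=C)cc(OC)c1C(=O)OCc1ccccc1 | intermediate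
14 | benzyl 2-heptyl-4-hydroxy-6-methoxybenzoate | CCCCCCCc1cc(O)cc(OC)c1C(=O)OCc1ccccc1 | intermediate
15 | 8-(2-heptyl-1,3-dioxolan-2-yl)oct-1-ene-1,3,5,7-tetrone (acylketene) | CCCCCCCC1(CC(=O)CC(=O)CC(=O)C=C=O)OCCO1 | intermediate (not isolated)
16 | benzyl 2-heptyl-4-{[8-(2-heptyl-1,3-dioxolan-2-yl)-3,5,7-trioxooctanoyl]oxy}-6-methoxybenzoate | CCCCCCCC1(CC(=O)CC(=O)CC(=O)CC(=O)Oc2cc(CCCCCCC)c(C(=O)OCc3ccccc3)c(OC)c2)OCCO1 | intermediate
17 | benzyl 4-[({2-hydroxy-2-[(2-heptyl-1,3-dioxolan-2-yl)methyl]-4,6-dioxocyclohexyl}carbonyl)oxy]-2-heptyl-6-methoxybenzoate (mixture of diastereomers and tautomers) | CCCCCCCC1(CC2(O)CC(=O)CC(=O)C2C(=O)Oc2cc(CCCCCCC)c(C(=O)OCc3ccccc3)c(OC)c2)OCCO1 | intermediate (not isolated)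
18 | benzyl 4-({2,4-dihydroxy-6-[(2-heptyl-1,3-dioxolan-2-yl)methyl]benzoyl}oxy)-2-heptyl-6-methoxybenzoate | CCCCCCCC1(Cc2cc(O)cc(O)c2C(=O)Oc2cc(CCCCCCC)c(C(=O)OCc3ccccc3)c(OC)c2)OCCO1 | intermediate
19 | benzyl 4-{[2,4-dihydroxy-6-(2-oxononyl)benzoyl]oxy}-2-heptyl-6-methoxybenzoate | CCCCCCCC(=O)Cc1cc(O)cc(O)c1C(=O)Oc1cc(CCCCCCC)c(C(=O)OCc2ccccc2)c(OC)c1 | intermediate
20 | 4-{[2,4-dihydroxy-6-(2-oxononyl)benzoyl]oxy}-2-heptyl-6-methoxybenzoic acid | CCCCCCCC(=O)Cc1cc(O)cc(O)c1C(=O)Oc1cc(CCCCCCC)c(C(=O)O)c(OC)c1 | target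

**Step count and risks**

Total step count: 13. Longest linear sequence: 9 steps (from 5-heptylresorcinol 9: steps 5, 6, 7, 8, 9, 10, 11, 12, 13).

Steps most likely to fail:

1. Step 11 (key step). Under base, the C5/C7 enolate may attack the aryl ester carbonyl, either by Claisen closure through C6 or by lactonization through the C5 enol oxygen. Either path expels the phenoxide of 14 faster than the C2–C7 aldol closes. The fallback sets out from 8 and comes back to the route at 20. The aldol aromatization is run on the diketo-dioxinone itself, which carries no leaving group. Et3N in CH2Cl2 at 20 °C should convert 8 into 7-hydroxy-5-[(2-heptyl-1,3-dioxolan-2-yl)methyl]-2,2-dimethyl-4H-1,3-benzodioxin-4-one F1. Benzylation of the free phenol (BnBr, K2CO3, acetone) would give 7-(benzyloxy)-5-[(2-heptyl-1,3-dioxolan-2-yl)methyl]-2,2-dimethyl-4H-1,3-benzodioxin-4-one F2. The sodium phenoxide of 14 (NaH, THF, 0 to 50 °C) would then open the benzodioxinone with loss of acetone to benzyl 4-({4-(benzyloxy)-2-hydroxy-6-[(2-heptyl-1,3-dioxolan-2-yl)methyl]benzoyl}oxy)-2-heptyl-6-methoxybenzoate F3. Dilute aqueous HCl in THF would free the ketone as benzyl 4-{[4-(benzyloxy)-2-hydroxy-6-(2-oxononyl)benzoyl]oxy}-2-heptyl-6-methoxybenzoate F4. Hydrogenolysis of both benzyl groups (H2, Pd/C, EtOAc) would give 20.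

2. Step 10. Bimolecular capture of acylketene 15 by the weakly nucleophilic phenol may be slow, and the aryl β-keto ester may revert thermally at 110 °C, so material could drain into a 4-hydroxy-2-pyrone by intramolecular capture through the C5 enol. The fallback sets out from 8 and comes back at 16. Thermolysis of 8 in PhMe at 110 °C (sealed tube) with 2-methylpropane-2-thiol, a far better ketene trap, should give S-tert-butyl 8-(2-heptyl-1,3-dioxolan-2-yl)-3,5,7-trioxooctanethioate F5. Thiophilic activation with AgO2CCF3 in THF at 20 °C in the presence of 14 would then transfer the acyl group to the phenol and give 16 without prolonged heating of the aryl ester.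

3. Step 4. The dianion 7 may take a proton from the α-methylene of Weinreb amide 3 instead of adding to it, and the amide enolate may then open the dioxolane by β-elimination. The fallback sets out from 2 and 6 and comes back at 8. Reduction of 2 with i-Bu2AlH in CH2Cl2 at −78 °C should give 2-(2-heptyl-1,3-dioxolan-2-yl)acetaldehyde F6. Aldol addition of dianion 7 (from 6, LiN(i-Pr)2, THF, −78 °C) to this aldehyde, a faster and less basicity-sensitive reaction than amide acylation, would give racemic 6-[5-(2-heptyl-1,3-dioxolan-2-yl)-4-hydroxy-2-oxopentyl]-2,2-dimethyl-4H-1,3-dioxin-4-one F7. Dess–Martin periodinane in CH2Cl2 would oxidize it to the 1,3-diketone 8.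

**Further compounds**
F1 | step 11 | 7-hydroxy-5-[(2-heptyl-1,3-dioxolan-2-yl)methyl]-2,2-dimethyl-4H-1,3-benzodioxin-4-one | CCCCCCCC1(Cc2cc(O)cc3OC(C)(C)OC(=O)c23)OCCO1
F2 | step 11 | 7-(benzyloxy)-5-[(2-heptyl-1,3-dioxolan-2-yl)methyl]-2,2-dimethyl-4H-1,3-benzodioxin-4-one | CCCCCCCC1(Cc2cc(OCc4ccccc4)cc3OC(C)(C)OC(=O)c23)OCCO1
F3 | step 11 | benzyl 4-({4-(benzyloxy)-2-hydroxy-6-[(2-heptyl-1,3-dioxolan-2-yl)methyl]benzoyl}oxy)-2-heptyl-6-methoxybenzoate | CCCCCCCC1(Cc2cc(OCc3ccccc3)cc(O)c2C(=O)Oc2cc(CCCCCCC)c(C(=O)OCc3ccccc3)c(OC)c2)OCCO1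
F4 | step 11 | benzyl 4-{[4-(benzyloxy)-2-hydroxy-6-(2-oxononyl)benzoyl]oxy}-2-heptyl-6-methoxybenzoate | CCCCCCCC(=O)Cc1cc(OCc2ccccc2)cc(O)c1C(=O)Oc1cc(CCCCCCC)c(C(=O)OCc2ccccc2)c(OC)c1
F5 | step 10 | S-tert-butyl 8-(2-heptyl-1,3-dioxolan-2-yl)-3,5,7-trioxooctanethioate | CCCCCCCC1(CC(=O)CC(=O)CC(=O)CC(=O)SC(C)(C)C)OCCO1
F6 | step 4 | 2-(2-heptyl-1,3-dioxolan-2-yl)acetaldehyde | CCCCCCCC1(CC=O)OCCO1
F7 | step 4 | 6-[5-(2-heptyl-1,3-dioxolan-2-yl)-4-hydroxy-2-oxopentyl]-2,2-dimethyl-4H-1,3-dioxin-4-one (racemic) | CCCCCCCC1(CC(O)CC(=O)CC2=CC(=O)OC(C)(C)O2)OCCO1
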